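**Strategy.** Ring C is disconnected at O1–C2 and C4–C4a. This leads back to an aryl 2-arylacrylate in which O1 still carries acyl carbon C4. In one telescoped operation, light shifts the acyl group from O1 to the ortho carbon C4a (photo-Fries). The freed O1–H then adds to the acrylate CH2 (C2) under a chiral bifunctional amine–thiourea, which protonates C3 on one face. The step exploits ring A: its para carbon C6 is blocked by OMe, its two ortho carbons are equivalent, and O5 and O7 are silylated, so only C4a and O1 can bond. C3, the only stereocentre, is an α-aryl ketone carbon created by protonation.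

Key step: step 7

Remarks: chroman-4-one numbering is used (O1, C2, C3, C4, C4a, C5–C8, C8a). TBS = tert-butyldimethylsilyl. The target is the 3R enantiomer.

Assumption: no close analogue predicts the sense of induction in step 7. The quinidine-derived thiourea is assumed to give 3R. If it gives 3S, the pseudoenantiomeric quinine-derived catalyst would be used.

Step 1
Reactants: 1 2-methoxyresorcinol (2-methoxybenzene-1,3-diol)
Product: 2 1,3-bis(tert-butyldimethylsilyloxy)-2-methoxybenzene
Conditions: TBSCl (2.4 equiv), imidazole (5 equiv), DMF, rt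
Reagents that add atoms: tert-butyldimethylsilyl chloride (TBSCl), CC(C)(C)[Si](C)(C)Cl
Why: Imidazole-promoted O-silylation of both phenols should be clean, and silyl ethers are chosen because they offer the borylation catalyst no competing arene C–H, are inert to the light of step 7 and leave under non-basic conditions.

Step 2
Reactants: 2 1,3-bis(tert-butyldimethylsilyloxy)-2-methoxybenzene
Product: 4 3,5-bis(tert-butyldimethylsilyloxy)-4-methoxyphenol, via aryl pinacol boronate 3 (not isolated)
Conditions: [Ir(OMe)(cod)]2 (1.5 mol %), dtbpy (3 mol %), B2pin2 (1.0 equiv), THF, 80 °C; then 30 % aq H2O2, pH 7 buffer (NaH2PO4/Na2HPO4), THF, 0 °C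
Reagents that add atoms: bis(pinacolato)diboron, CC1(C)OB(OC1(C)C)B1OC(C)(C)C(C)(C)O1 (boron unit of 3); hydrogen peroxide, OO (phenol oxygen of 4)
Why: Sterically governed iridium-catalysed aromatic C–H borylation should take the only ring C–H without an ortho substituent (para to OMe), and ipso-oxidation of the C–B bond at neutral pH then gives the phenol while the aryl silyl ethers survive.

Step 3
Reactants: 4 3,5-bis(tert-butyldimethylsilyloxy)-4-methoxyphenol; 5 2,3-dibromopropanoyl chloride
Product: 7 3,5-bis(tert-butyldimethylsilyloxy)-4-methoxyphenyl 2-bromoprop-2-enoate, via dibromopropanoate ester 6 (not isolated)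
Conditions: Et3N (2.3 equiv), CH2Cl2, −20 °C → rt
Reagents that add atoms: none
Why: O-acylation followed by amine-induced loss of HBr from the 2,3-dibromopropanoate (acylation/E1cB elimination) is the standard entry to 2-bromoacrylates and brings in C2, C3 and C4 of the target.

Step 4
Reactants: 8 2,3-dimethoxyphenol
Product: 9 tert-butyl(2,3-dimethoxyphenoxy)dimethylsilane
Conditions: TBSCl (1.2 equiv), imidazole (2.5 equiv), DMF, rt
Reagents that add atoms: tert-butyldimethylsilyl chloride (TBSCl), CC(C)(C)[Si](C)(C)Cl
Why: Standard imidazole-promoted O-silylation masks the ring B phenol with the same group as ring A, so that one final step frees all three phenols.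

Step 5
Reactants: 9 tert-butyl(2,3-dimethoxyphenoxy)dimethylsilane
Product: 10 2-[3-(tert-butyldimethylsilyloxy)-4,5-dimethoxyphenyl]-4,4,5,5-tetramethyl-1,3,2-dioxaborolane
Conditions: [Ir(OMe)(cod)]2 (1.5 mol %), dtbpy (3 mol %), B2pin2 (1.0 equiv), THF, 80 °C
Reagents that add atoms: bis(pinacolato)diboron, CC1(C)OB(OC1(C)C)B1OC(C)(C)C(C)(C)O1
Why: Iridium-catalysed C–H borylation is steered by sterics to C5, the only C–H flanked by two hydrogens, which gives exactly the 3-oxy-4,5-dimethoxyphenyl pattern of ring B.

Step 6
Reactants: 7 3,5-bis(tert-butyldimethylsilyloxy)-4-methoxyphenyl 2-bromoprop-2-enoate; 10 2-[3-(tert-butyldimethylsilyloxy)-4,5-dimethoxyphenyl]-4,4,5,5-tetramethyl-1,3,2-dioxaborolane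
Product: 11 3,5-bis(tert-butyldimethylsilyloxy)-4-methoxyphenyl 2-[3-(tert-butyldimethylsilyloxy)-4,5-dimethoxyphenyl]prop-2-enoate
Conditions: Pd(OAc)2 (3 mol %), SPhos (6 mol %), K3PO4 (2 equiv), toluene/H2O (20:1), 40 °C
Reagents that add atoms: none
Why: In this Suzuki–Miyaura coupling zerovalent palladium should insert readily into the activated vinylic C–Br bond, and the mild phosphate base in a largely non-aqueous two-phase medium should spare the aryl ester and the silyl ethers.

Step 7
Reactants: 11 3,5-bis(tert-butyldimethylsilyloxy)-4-methoxyphenyl 2-[3-(tert-butyldimethylsilyloxy)-4,5-dimethoxyphenyl]prop-2-enoate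
Product: 14 (3R)-5,7-bis(tert-butyldimethylsilyloxy)-3-[3-(tert-butyldimethylsilyloxy)-4,5-dimethoxyphenyl]-6-methoxychroman-4-one, via hydroxy enone 12 (not isolated), via chromene enol 13 (not isolated)
Conditions: hν (300 nm), degassed toluene (5 mM), FEP flow coil, −20 °C; outflow run directly into 1-[3,5-bis(trifluoromethyl)phenyl]-3-[(9R)-6'-methoxycinchonan-9-yl]thiourea (from 9-amino-9-deoxy-epi-quinidine, 10 mol %), toluene, −40 °C, dark; AcOH quench
Reagents that add atoms: none
Why: Proposed new method: excitation of the aryl ester chromophore should break O1–C4 homolytically to a solvent-caged phenoxyl/2-arylacryloyl radical pair (an sp2-bound acyl radical that does not lose CO), which recombines at an ortho carbon and tautomerises to hydroxy enone 12, so making C4–C4a; this half is a photo-Fries rearrangement, known for aryl cinnamates and aryl 3-methylbut-2-enoates, whose products are closed to chromanones by base. In 12 the O1–H···O=C4 hydrogen bond turns O1 away from C2, so uncatalysed closure should be slow in cold toluene until the stream meets the catalyst in the dark, where the quinuclidine nitrogen takes the O1 proton and the thiourea binds the C4 oxygen. Ring C then closes by a 6-endo-trig oxa-Michael addition of O1 to C2 and gives catalyst-bound enol(ate) 13. C3 is set last, when the quinuclidinium N–H, fixed by the thiourea–enolate contact, hands its proton to one face of the C3=C4 bond, so the catalyst is the only control element. The closest known reaction types are the tandem hetero-Michael addition/enantioselective protonation of 2-substituted acrylates under bifunctional amine catalysts and the amino-alcohol-catalysed enantioselective ketonisation of 2H-chromen-4-ols; new are the 3-aryl case and the link to the photochemical acyl shift. The regioselectivity that is needed comes from the substrate (C6 para to O1 bears OMe, both ortho carbons are equivalent, O5 and O7 are silylated, so the 8-methoxy isomer cannot form), and flow irradiation plus a cold AcOH quench keep 14 away from light-induced α-cleavage and amine-induced enolisation.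

Step 8
Reactants: 14 (3R)-5,7-bis(tert-butyldimethylsilyloxy)-3-[3-(tert-butyldimethylsilyloxy)-4,5-dimethoxyphenyl]-6-methoxychroman-4-one
Product: 15 (3R)-5,7-dihydroxy-3-(3-hydroxy-4,5-dimethoxyphenyl)-6-methoxychroman-4-one (target)
Conditions: Et3N·3HF (excess), THF, 0 °C → rt; work-up at pH 6
Reagents that add atoms: none
Why: Fluoride-driven cleavage of the three aryl Si–O bonds runs in a mildly acidic medium, where neither enolisation at C3 nor base-induced retro-oxa-Michael opening of ring C should occur, so the 3R centre is kept.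

**Compound list**
1 | 2-methoxyresorcinol | COc1c(O)cccc1O | starting material
2 | 1,3-bis(tert-butyldimethylsilyloxy)-2-methoxybenzene | COc1c(O[Si](C)(C)C(C)(C)C)cccc1O[Si](C)(C)C(C)(C)C | intermediate
3 | 2-[3,5-bis(tert-butyldimethylsilyloxy)-4-methoxyphenyl]-4,4,5,5-tetramethyl-1,3,2-dioxaborolane | COc1c(O[Si](C)(C)C(C)(C)C)cc(B2OC(C)(C)C(C)(C)O2)cc1O[Si](C)(C)C(C)(C)C | intermediate
4 | 3,5-bis(tert-butyldimethylsilyloxy)-4-methoxyphenol | COc1c(O[Si](C)(C)C(C)(C)C)cc(O)cc1O[Si](C)(C)C(C)(C)C | intermediate
5 | 2,3-dibromopropanoyl chloride (racemic) | O=C(Cl)C(Br)CBr | starting material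
6 | 3,5-bis(tert-butyldimethylsilyloxy)-4-methoxyphenyl 2,3-dibromopropanoate (racemic) | O=C(Oc1cc(O[Si](C)(C)C(C)(C)C)c(OC)c(O[Si](C)(C)C(C)(C)C)c1)C(Br)CBr | intermediate
7 | 3,5-bis(tert-butyldimethylsilyloxy)-4-methoxyphenyl 2-bromoprop-2-enoate | C=C(Br)C(=O)Oc1cc(O[Si](C)(C)C(C)(C)C)c(OC)c(O[Si](C)(C)C(C)(C)C)c1 | intermediate
8 | 2,3-dimethoxyphenol | COc1cccc(O)c1OC | starting material
9 | tert-butyl(2,3-dimethoxyphenoxy)dimethylsilane | COc1cccc(O[Si](C)(C)C(C)(C)C)c1OC | intermediate
10 | 2-[3-(tert-butyldimethylsilyloxy)-4,5-dimethoxyphenyl]-4,4,5,5-tetramethyl-1,3,2-dioxaborolane | COc1cc(B2OC(C)(C)C(C)(C)O2)cc(O[Si](C)(C)C(C)(C)C)c1OC | intermediate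
11 | 3,5-bis(tert-butyldimethylsilyloxy)-4-methoxyphenyl 2-[3-(tert-butyldimethylsilyloxy)-4,5-dimethoxyphenyl]prop-2-enoate | C=C(C(=O)Oc1cc(O[Si](C)(C)C(C)(C)C)c(OC)c(O[Si](C)(C)C(C)(C)C)c1)c1cc(OC)c(OC)c(O[Si](C)(C)C(C)(C)C)c1 | intermediate
12 | 1-[2,4-bis(tert-butyldimethylsilyloxy)-6-hydroxy-3-methoxyphenyl]-2-[3-(tert-butyldimethylsilyloxy)-4,5-dimethoxyphenyl]prop-2-en-1-one | C=C(C(=O)c1c(O)cc(O[Si](C)(C)C(C)(C)C)c(OC)c1O[Si](C)(C)C(C)(C)C)c1cc(OC)c(OC)c(O[Si](C)(C)C(C)(C)C)c1 | intermediate
13 | 5,7-bis(tert-butyldimethylsilyloxy)-3-[3-(tert-butyldimethylsilyloxy)-4,5-dimethoxyphenyl]-6-methoxy-2H-chromen-4-ol | OC1=C(c2cc(OC)c(OC)c(O[Si](C)(C)C(C)(C)C)c2)COc2cc(O[Si](C)(C)C(C)(C)C)c(OC)c(O[Si](C)(C)C(C)(C)C)c12 | intermediate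
14 | (3R)-5,7-bis(tert-butyldimethylsilyloxy)-3-[3-(tert-butyldimethylsilyloxy)-4,5-dimethoxyphenyl]-6-methoxychroman-4-one | COc1cc([C@@H]2COc3cc(O[Si](C)(C)C(C)(C)C)c(OC)c(O[Si](C)(C)C(C)(C)C)c3C2=O)cc(O[Si](C)(C)C(C)(C)C)c1OC | intermediate
15 | (3R)-5,7-dihydroxy-3-(3-hydroxy-4,5-dimethoxyphenyl)-6-methoxychroman-4-one | COc1cc([C@@H]2COc3cc(O)c(OC)c(O)c3C2=O)cc(O)c1OC | target

**Total step count:** 8. **Longest linear sequence:** 6 (steps 1, 2, 3, 6, 7, 8).

**Steps most likely to fail**

Step 7 (proposed new method). Several processes could go wrong: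
- Excitation energy may drain into the styrene-type chromophore of the acrylate, so that the acyl shift is inefficient.
- Radicals may escape the solvent cage.
- Part of the hydroxy enone may close before it meets the catalyst.
- The facial selectivity of the protonation may be poor.

The fallback uses known chemistry and sets out from 11. The established tandem photo-Fries/base-induced oxa-Michael sequence (hν 300 nm, toluene, then DBU 5 mol %) should give the racemic silylated isoflavanone F1. Noyori-type asymmetric transfer hydrogenation with dynamic kinetic resolution follows (RuCl(p-cymene)[(R,R)-TsDPEN], HCO2H/Et3N 5:2, EtOAc, rt). Here C3 racemises through the enol while the catalyst reduces the 3R ketone from one face, which should give the cis-(3R,4R)-isoflavan-4-ol F2. Dess–Martin oxidation (CH2Cl2, 0 °C) comes back to the route at 14.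

Step 6. The aqueous base may hydrolyse the aryl ester, the bromoacrylate may oligomerise under base or palladium, and protodeboronation may compete. The fallback sets out from 10 and does the cross-coupling before any aryl ester exists. Suzuki–Miyaura coupling with commercial 2-bromoacrylic acid (Pd(OAc)2, SPhos, K3PO4, THF/H2O, 40 °C) should give the 2-arylacrylic acid F3. Steglich-type esterification of this acid with phenol 4 (EDC·HCl, catalytic DMAP, CH2Cl2, 0 °C) comes back to the route at 11, bypassing 7.

Step 3. Triethylamine or unreacted phenoxide may add to the bromoacrylate as it forms (addition–elimination), and the product may oligomerise on concentration. The fallback sets out from boronate 3, isolated after the borylation half of step 2, and makes the aryl–O bond from the arene side without any amine. Pinacol cleavage (NaIO4, NH4OAc, acetone/H2O, rt) should give the arylboronic acid F4. Chan–Lam acyloxylation with 2-bromoacrylic acid (Cu(OTf)2, urea, EtOAc, 60 °C, air) comes back to the route at 7.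

**Further compounds**
F1 | step 7 | racemic 5,7-bis(tert-butyldimethylsilyloxy)-3-[3-(tert-butyldimethylsilyloxy)-4,5-dimethoxyphenyl]-6-methoxychroman-4-one | COc1cc(C2COc3cc(O[Si](C)(C)C(C)(C)C)c(OC)c(O[Si](C)(C)C(C)(C)C)c3C2=O)cc(O[Si](C)(C)C(C)(C)C)c1OC
F2 | step 7 | (3R,4R)-5,7-bis(tert-butyldimethylsilyloxy)-3-[3-(tert-butyldimethylsilyloxy)-4,5-dimethoxyphenyl]-6-methoxychroman-4-ol | COc1cc([C@@H]2COc3cc(O[Si](C)(C)C(C)(C)C)c(OC)c(O[Si](C)(C)C(C)(C)C)c3[C@@H]2O)cc(O[Si](C)(C)C(C)(C)C)c1OC
F3 | step 6 | 2-[3-(tert-butyldimethylsilyloxy)-4,5-dimethoxyphenyl]prop-2-enoic acid | C=C(C(=O)O)c1cc(OC)c(OC)c(O[Si](C)(C)C(C)(C)C)c1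
F4 | step 3 | [3,5-bis(tert-butyldimethylsilyloxy)-4-methoxyphenyl]boronic acid | COc1c(O[Si](C)(C)C(C)(C)C)cc(B(O)O)cc1O[Si](C)(C)C(C)(C)C
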